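The readings were generated by integration for substances that don't exist.

There are 3 questions on this flask, and the examiner leads up to them with questions of his own.

| flask | starting material | partner | free catalyst | precatalyst | remark | time |
|---|---|---|---|---|---|---|
| birch | 4 mM | 2 mM (fed, over 25 s) | 20 µM | 1 µM | run made earlier |  |
| flask | 2.0 mM | 2.00 mM (fed, over 25 s) | 20 µM | 1.0 µM |  | 10 min |

- birch (time / min: product / %): 0.500: 22.6; 1.00: 39.9; 1.50: 44.3; 2.00: 46.4; 2.50: 46.6; 3.00: 48.8

(readings scatter by 0.5 percentage points)

- the state of affairs at 10 min: stopped, and by what, or still going (it is still moving / all of the starting material has reacted / the partner has run out first / no working catalyst is left)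
- how much product there is at 10 min, in percent of the starting material charged
- amount of product if the flask were left three thousand times as long, in percent of the starting material charged

- steps thought possible: partner + second catalyst + intermediate -> second catalyst + product; partner + precatalyst -> second catalyst + spent reagent; intermediate -> decomposed reagent; starting material + free catalyst -> free catalyst + intermediate
- the reaction counts as stopped when no species that holds the starting material changes by six tenths of a point or more over the second half of the time

**Where does the material go?** I assume that within seconds free catalyst turns the starting material into intermediate. The birch run reports product alone, so it doesn't test that. Intermediate then has two exits: with partner to product, or by itself to decomposed reagent. If f is the partner left as a fraction of its charge, and h is the fraction at which both exits run equal, the share going to product is f/(f+h).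

**What does the birch run say about h?** Each product takes one partner, so birch partner stands at 54.8 %, 20.2 % and 7.20 % at 0.500 min, 1.00 min and 2.00 min. Its pseudo-first-order constant falls from 2.00 min⁻¹ to 1.03 min⁻¹. That constant follows the intermediate, which is the charge minus the partner used minus h times the logarithm of the inverse of f. Matching the two constants gives the even-split level, the partner fraction at which the exits run equal, as 0.279. It is a rough reading, since it rests on scattered points.

**And this flask?** The charges are equal, so the intermediate is gone when f equals h times the logarithm of the inverse of f. That gives 31.8 %, and the right side returns 32.0 %. I commit to 68.2 % product.

**But partner is left over: won't waiting give more?** Not without intermediate. The same reading puts its decomposition half-life near 1.28 min, and 10 min is 7.81 of those, so I expect this flask to have stopped.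

The forecast says all of the starting material has reacted, with 75 % at 10 min and 75 % in the long run (“Waiting longer adds nothing”), which is a higher yield than my reckoning gives.

The flask gives all of the starting material has reacted, with 68.7 % and 68.7 %.

    partner + second catalyst + intermediate → second catalyst + product (k = 1.90 × 10⁷ L² mol⁻² s⁻¹)
    partner + precatalyst → second catalyst + spent reagent (k = 84.0 L mol⁻¹ s⁻¹)
    intermediate → decomposed reagent (k = 0.00670 s⁻¹)
    starting material + free catalyst → free catalyst + intermediate (k = 50000 L mol⁻¹ s⁻¹)

This flask has come to rest. Over the second half of the time the largest change is 0.21 percentage points, and intermediate is 0 % at 10.0 min. Ten times the time changes nothing: product stands at 68.7 % at 100 min, and partner stays at 31.3 %, close to my f of 31.8 %.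

The neighbour flask holds 2.5 × 10⁻⁴ mM of precatalyst, so if second catalyst scales with it, h becomes 1.12, f becomes 58.5 %, and product 41.5 %. The neighbour gives 45.8 %, with 54 % of its partner left.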